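**Remark on the chemistry:** flavone numbering (O1, C2–C4, C4a, C5–C8, C8a; ring B C1'–C6') is used for every chromenone in the route. The target is achiral.

## The problem

The target 14 is a flavone: a chromen-4-one (rings A and C) that carries at C2 a ring B with five of its six positions substituted. It has no stereocenter, so the task is entirely one of oxygenation pattern and regiochemistry. Ring A bears OH at C5 and OMe at C6 and C7; ring B bears OMe at C2', C3' and C4' and a free OH at C6', ortho to the C2–C1' bond. Both aryl units are therefore the same 2-oxy-4,5,6-trioxygenated phenyl group, and the open 1,3-diketone is C2-symmetric except for one O-methyl group. Two things are hard: an oxygen must be placed at C6' of a ring whose more nucleophilic free position is C5', and the 5-oxygen must be distinguished from its neighbours at C6 and C7. The compound is also fragile: the polymethoxy rings are easily oxidized, the 6-methoxy group next to a chelated 5-oxygen can be lost to Lewis acids, and a flavone with free phenols at C5 and C6' can open to its diketone in hot acid or base and reclose through a different oxygen. The feature that allows a short route is the unsubstituted C3 of ring C. A carboxyl oxygen placed there closes a six-membered ring with the carboxyl carbon, C3, C2, C1' and C6'; C6' is the only hydrogen-bearing carbon ortho to C1'; and the carboxyl carbon can afterwards leave as carbon dioxide.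

## Retrosynthesis

**14 from 12 (O–CH3 bond at C5).** The 5-methoxy group is the only one peri to the C4 carbonyl, so chelation-controlled demethylation can single it out. Placing this cut last keeps a free, chelated 5-phenol away from the lithiation and the anodic oxidation. Precursor 12, 6'-hydroxy-5,6,7,2',3',4'-hexamethoxyflavone, has ring A uniformly methylated. The forward step must spare the 6-methoxy group and use a cold, short work-up.

**12 from 9 (C3–carboxyl bond and lactone acyl–oxygen bond).** Direct hydroxylation of C6'–H in a hexamethoxyflavone has no handle: electrophiles prefer C5', and the C4 carbonyl directs metals to ring A. The 6'-oxygen is therefore traced back to lactone 9, in which it is tied to a carboxyl on C3. Simply heating the hydroxy acid is not expected to remove that carbon, because the acid recloses to 9 on acidification and its carboxyl sits on an sp2 carbon. The forward step instead opens both the lactone and the pyranone with hydroxide to the diaroylacetic acid 10, a true β-keto acid that loses carbon dioxide to give diketone 11. Because 11 is C2-symmetric, reclosure through either phenol can only give 12.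

**9 from 8 (C6'–O bond; key disconnection).** Cutting the lactone C6'–O bond leads to the flavone-3-carboxylic acid 8, whose ring B is a plain 2,3,4-trimethoxyphenyl group. The neighbouring options are weaker. A 6'-halide for a copper-mediated closure would need halogenation at the less reactive ring position. Carrying the oxygen from the start would need a tetraoxygenated benzaldehyde made in several steps. The forward reaction is an anodic dehydrogenative lactonization, and it must choose C6'–H over the methoxylated C2' and over ring A.

**8 from 6 (C3–CO2H bond).** Building the carboxyl in before ring closure, through an o-hydroxyaryl β-ketoester, is avoided because the free phenol of such an ester closes onto it to give a 4-hydroxycoumarin. Carboxylating the finished flavone 6 through its 3-lithio derivative 7 is direct and uses carbon dioxide as the one-carbon unit. The forward step needs deprotonation at C3 rather than at a ring carbon.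

**6 from 5, and 5 from 3 and 4 (O1–C2 bond; Cα–Cβ bond).** The flavone is opened to the 2'-hydroxychalcone 5, and this to acetophenone 3 and 2,3,4-trimethoxybenzaldehyde 4. The acylation–rearrangement route through a benzoyl chloride reaches 6 too, but costs one more step. The forward steps are an aldol condensation and an oxidative cyclization, both routine on this substitution pattern.

**3 from 1 (aryl–acetyl bond).** The two free positions of 3,4,5-trimethoxyphenol 1 are equivalent and ortho to the hydroxyl, so C-acetylation can give only 3.

## Roads not taken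

**Alternative 1: symmetric diarylisoxazole by nitrile oxide cycloaddition.**
- **Cut:** C2–C3 and the C4–O bond of a masked 1,3-diketone.
- **Forward key step:** 2-(benzyloxy)-4,5,6-trimethoxybenzonitrile oxide A1 adds to 1-(benzyloxy)-2-ethynyl-3,4,5-trimethoxybenzene A2 to give the 3,5-diarylisoxazole A3. Reductive N–O cleavage with hydrolysis, then hydrogenolysis of both benzyl ethers, would lead to 11 and on through 12 to 14.
- **Merits:** the hidden symmetry is used from the outset, the 6'-oxygen is present from the start, the cycloaddition regiochemistry with a terminal alkyne is reliable, and no oxidation of an electron-rich ring is needed.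
- **Weak points:** A1 and A2 must each be made from 1 by benzylation, formylation and then, separately, oxime formation or alkyne homologation. The cycloaddition joins two di-ortho-substituted partners. The isoxazole must then be unmasked.
- **Comparison:** this road is safer at the ring B oxygen and needs no electrolysis. The chosen plan is several steps shorter and takes both aryl units directly from commercial compounds. The final 5-O-demethylation is common to both.

**Alternative 2: two-directional diacylation with a malonyl unit.**
- **Cut:** C4–C4a and C2–C1'.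
- **Forward key step:** malonyl dichloride A4 acylates two molecules of 1-(benzyloxy)-3,4,5-trimethoxybenzene A5 ortho to the benzyloxy group, giving 1,3-bis[2-(benzyloxy)-4,5,6-trimethoxyphenyl]propane-1,3-dione A6. Hydrogenolysis then gives 11.
- **Merits:** on paper this is the shortest route of the four: benzylation, diacylation, hydrogenolysis, cyclodehydration and demethylation, two steps fewer than the chosen plan.
- **Weak points:** after the first acylation the remaining acid chloride sits five atoms from the ortho ether oxygen. Lewis acids strong enough to drive the acylation also cleave that ether, so closure to a 4-hydroxycoumarin should beat intermolecular attack on a second, hindered arene. A4 also self-condenses through its ketene.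
- **Comparison:** if the diacylation worked, this road would be better in step count. The chosen plan reaches the same diketone 11 through steps that each have close precedent.

**Alternative 3: ring A by cyclobutenone ring expansion.**
- **Cut:** C4a–C5, with ring A built last on a pyranone.
- **Forward key step:** heating the racemic 4-(pyranon-2-yl)-2,3-dimethoxycyclobutenone A7 opens it to a vinylketene, which closes onto the pyranone carbon next to the carbonyl. Tautomerization gives the 6'-O-benzyl ether A8 of the target, and hydrogenolysis would finish.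
- **Merits:** the 5-hydroxyl is formed free and already distinct from the 6- and 7-methoxy groups. The Lewis acid demethylation and its risk at C6 disappear; in this respect the road is better than the chosen one.
- **Weak points:** A7 requires a 2-metalated 6-aryl-4-pyranone, its addition to a squaric ester and a deoxygenation. A 4-pyranone double bond is an unusual partner in this electrocyclization. Ring B must still be made with four oxygens.
- **Comparison:** the chosen plan has far simpler starting materials and a shorter sequence of classical flavone reactions.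

Key step: step 5

## Route

**Step 1**
Reactants: 1 3,4,5-trimethoxyphenol
Product: 3 1-(6-hydroxy-2,3,4-trimethoxyphenyl)ethan-1-one, via difluoroboron chelate 2 (not isolated)
Conditions: AcOH, BF3·OEt2, 85 °C; then H2O, 50 °C
Reagents that add atoms: acetic acid, CC(=O)O
Why: Friedel–Crafts C-acetylation (one-pot Fries-type) of an activated phenol; both free ring positions of 1 are equivalent and ortho to the hydroxyl, so only one ketone can form, and the chelate 2 shields it from a second acylation until it is hydrolysed on work-up.

**Step 2**
Reactants: 3 1-(6-hydroxy-2,3,4-trimethoxyphenyl)ethan-1-one; 4 2,3,4-trimethoxybenzaldehyde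
Product: 5 (E)-1-(6-hydroxy-2,3,4-trimethoxyphenyl)-3-(2,3,4-trimethoxyphenyl)prop-2-en-1-one
Conditions: KOH (50% aq), EtOH, rt; then dil. HCl
Reagents that add atoms: none
Why: Claisen–Schmidt condensation of a methyl ketone with a non-enolizable aldehyde; dehydration gives the conjugated (E)-enone as the thermodynamic alkene, and any flavanone formed by conjugate addition of the phenoxide is oxidized to the same flavone in step 3.

**Step 3**
Reactants: 5 (E)-1-(6-hydroxy-2,3,4-trimethoxyphenyl)-3-(2,3,4-trimethoxyphenyl)prop-2-en-1-one
Product: 6 5,6,7-trimethoxy-2-(2,3,4-trimethoxyphenyl)-4H-chromen-4-one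
Conditions: I2 (10 mol %), DMSO, 130 °C
Reagents that add atoms: none
Why: Iodine/DMSO oxidative cyclization of a 2'-hydroxychalcone (oxa-Michael closure, then iodination and elimination, with DMSO reoxidizing the HI), the standard entry to 5,6,7-trimethoxyflavones; the alkene geometry of 5 is erased.

**Step 4**
Reactants: 6 5,6,7-trimethoxy-2-(2,3,4-trimethoxyphenyl)-4H-chromen-4-one
Product: 8 5,6,7-trimethoxy-4-oxo-2-(2,3,4-trimethoxyphenyl)-4H-chromene-3-carboxylic acid, via 3-lithioflavone 7 (not isolated)
Conditions: LiN(i-Pr)2 (1.5 equiv), THF, −78 °C; CO2 (g), −78 °C → rt; aq. HCl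
Reagents that add atoms: carbon dioxide, O=C=O
Why: C3 lithiation of a flavone with a lithium amide followed by carboxylation, a known way to flavone-3-carboxylic acids; the C4 carbonyl and the 2'-methoxy oxygen hold lithium at the only vinylic C–H, and the amide base is too weak to metalate the ring C–H bonds at −78 °C. Carboxylating after ring C exists avoids an o-hydroxyaryl β-ketoester, which would close to a 4-hydroxycoumarin.

**Step 5**
Reactants: 8 5,6,7-trimethoxy-4-oxo-2-(2,3,4-trimethoxyphenyl)-4H-chromene-3-carboxylic acid
Product: 9 1,2,3,8,9,10-hexamethoxy-6H,7H-chromeno[4,3-b]chromene-6,7-dione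
Conditions: undivided cell, graphite anode, Pt cathode, constant current 5 mA cm−2 (about 2.5 F mol−1), n-Bu4NBF4 (0.1 M), 2,6-lutidine (1 equiv), MeCN/HFIP 4:1, rt
Reagents that add atoms: none
Why: Anodic dehydrogenative C–H/O–H lactonization, known for biaryl-2-carboxylic acids (giving benzo[c]chromen-6-ones) and for 3,3-diarylacrylic acids (giving 4-arylcoumarins); acid 8 is a β-aryl acrylic acid of this kind locked in ring C. The lutidinium carboxylate of 8 is oxidized at graphite to an acyloxy radical, or ring B to its radical cation at a similar potential, and in either case the carboxyl oxygen bonds to C6'. The ring formed is the six-membered O–C(=O)–C3=C2–C1'=C6' lactone, a 6-exo-trig closure onto the C5'=C6' π bond; the alternative spiro attack at C1' is reversible and can only drain into the same lactone by acyloxy shift. A second one-electron oxidation and loss of the C6' proton restore ring B, while protons are reduced to H2 at the Pt cathode, so no chemical oxidant is consumed. Site selectivity rests on geometry and not on electronics: the carboxyl reaches only C2' and C6', C5' and ring A are out of range, and of the two only C6' carries a hydrogen whose loss can rearomatize the ring. Attack at the methoxylated C2' is hindered and reversible, and rotation about C2–C1' (two ortho substituents only) lets the carboxyl face C6'. An acyloxy radical on an sp2 carbon loses carbon dioxide slowly, so closure should outrun Kolbe-type decarboxylation, and lactone 9, whose new oxygen is acylated, is harder to oxidize than the carboxylate of 8. No stereocenter is created.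

**Step 6**
Reactants: 9 1,2,3,8,9,10-hexamethoxy-6H,7H-chromeno[4,3-b]chromene-6,7-dione
Product: 12 2-(6-hydroxy-2,3,4-trimethoxyphenyl)-5,6,7-trimethoxy-4H-chromen-4-one, via diaroylacetic acid 10 (not isolated), via symmetric 1,3-diketone 11 (not isolated)
Conditions: NaOH (2 M aq), 1,4-dioxane, 70 °C; then H2SO4 to pH 2, rt; then AcOH, H2SO4 (cat.), 90 °C
Reagents that add atoms: water, O (delivered as hydroxide; it supplies the hydrogens at C3 and on the 6'-oxygen, and its oxygen can end up in ring C after reclosure)
Why: Hydroxide opens the aryl lactone and, by conjugate addition at C2, the doubly activated pyranone, giving the salt of 10; on acidification this 2-acyl-3-oxo acid loses carbon dioxide, the classical alkaline degradation of 4-hydroxycoumarin-type lactones to o-hydroxyaryl ketones. Diketone 11 is C2-symmetric, so acid cyclodehydration gives 12 whichever phenol closes onto whichever carbonyl; sulfuric acid is used because it offers no nucleophile for O-demethylation.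

**Step 7**
Reactants: 12 2-(6-hydroxy-2,3,4-trimethoxyphenyl)-5,6,7-trimethoxy-4H-chromen-4-one
Product: 14 5-hydroxy-2-(6-hydroxy-2,3,4-trimethoxyphenyl)-6,7-dimethoxy-4H-chromen-4-one, via bis(dichloroboryloxy)flavone 13 (not isolated)
Conditions: BCl3 (1 M in CH2Cl2, 2.5 equiv), CH2Cl2, −78 → 0 °C; then H2O, 0 °C
Reagents that add atoms: none
Why: Chelation-controlled O-demethylation: BCl3 bridges the C4 carbonyl and the peri 5-methoxy oxygen and chloride removes that methyl group, the standard selective 5-O-demethylation of 5,6,7-trimethoxyflavones; the other five methoxy groups have no carbonyl partner. The 6'-phenol rides through as its dichloroborate in 13, and cold water releases both oxygens without the heat or strong acid that could open ring C.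

## Compound list

1 | 3,4,5-trimethoxyphenol | COc1cc(O)cc(OC)c1OC | starting material
2 | difluoroboron chelate of 3 (2,2-difluoro-5,6,7-trimethoxy-4-methyl-1,3,2-benzodioxaborinin-3-ium-2-uide) | CC1=[O+][B-](F)(F)Oc2cc(OC)c(OC)c(OC)c12 | intermediate
3 | 1-(6-hydroxy-2,3,4-trimethoxyphenyl)ethan-1-one | CC(=O)c1c(O)cc(OC)c(OC)c1OC | intermediate
4 | 2,3,4-trimethoxybenzaldehyde | COc1ccc(C=O)c(OC)c1OC | starting material
5 | (E)-1-(6-hydroxy-2,3,4-trimethoxyphenyl)-3-(2,3,4-trimethoxyphenyl)prop-2-en-1-one | COc1ccc(/C=C/C(=O)c2c(O)cc(OC)c(OC)c2OC)c(OC)c1OC | intermediate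
6 | 5,6,7-trimethoxy-2-(2,3,4-trimethoxyphenyl)-4H-chromen-4-one (5,6,7,2',3',4'-hexamethoxyflavone) | COc1ccc(-c2cc(=O)c3c(OC)c(OC)c(OC)cc3o2)c(OC)c1OC | intermediate
7 | 3-lithio-5,6,7-trimethoxy-2-(2,3,4-trimethoxyphenyl)-4H-chromen-4-one | COc1ccc(-c2oc3cc(OC)c(OC)c(OC)c3c(=O)c2[Li])c(OC)c1OC | intermediate
8 | 5,6,7-trimethoxy-4-oxo-2-(2,3,4-trimethoxyphenyl)-4H-chromene-3-carboxylic acid | OC(=O)c1c(-c2ccc(OC)c(OC)c2OC)oc2cc(OC)c(OC)c(OC)c2c1=O | intermediate
9 | 1,2,3,8,9,10-hexamethoxy-6H,7H-chromeno[4,3-b]chromene-6,7-dione (lactone between the C3 carboxyl and the C6' oxygen) | O=C1Oc2cc(OC)c(OC)c(OC)c2-c2oc3cc(OC)c(OC)c(OC)c3c(=O)c21 | intermediate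
10 | 3-(6-hydroxy-2,3,4-trimethoxyphenyl)-2-(6-hydroxy-2,3,4-trimethoxybenzoyl)-3-oxopropanoic acid | OC(=O)C(C(=O)c1c(O)cc(OC)c(OC)c1OC)C(=O)c1c(O)cc(OC)c(OC)c1OC | intermediate
11 | 1,3-bis(6-hydroxy-2,3,4-trimethoxyphenyl)propane-1,3-dione | O=C(CC(=O)c1c(O)cc(OC)c(OC)c1OC)c1c(O)cc(OC)c(OC)c1OC | intermediate
12 | 2-(6-hydroxy-2,3,4-trimethoxyphenyl)-5,6,7-trimethoxy-4H-chromen-4-one (6'-hydroxy-5,6,7,2',3',4'-hexamethoxyflavone) | COc1cc(O)c(-c2cc(=O)c3c(OC)c(OC)c(OC)cc3o2)c(OC)c1OC | intermediate
13 | 5,6'-bis(dichloroboryloxy)-6,7,2',3',4'-pentamethoxyflavone | COc1cc(OB(Cl)Cl)c(-c2cc(=O)c3c(OB(Cl)Cl)c(OC)c(OC)cc3o2)c(OC)c1OC | intermediate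
14 | 5-hydroxy-2-(6-hydroxy-2,3,4-trimethoxyphenyl)-6,7-dimethoxy-4H-chromen-4-one (5,6'-dihydroxy-6,7,2',3',4'-pentamethoxyflavone) | COc1cc(O)c(-c2cc(=O)c3c(O)c(OC)c(OC)cc3o2)c(OC)c1OC | target

## Step count and risks

Total: 7 steps. Longest linear sequence: 7 steps (1 to 14); aldehyde 4 enters at step 2.

**Step 5 (key step).** The most likely failure is oxidation of the trimethoxyaryl rings in competition with the closure. The carboxylate and ring B are oxidized at similar potentials, so radical-cation coupling, capture by solvent or dearomatizing attack at the methoxylated C2' could consume 8. The fallback sets out from 8 and returns at 9. It replaces electron transfer by carboxylate-directed C–H palladation: Pd(OAc)2 (cat.), PhI(OAc)2, KOAc, N-acetylglycine, t-BuOH, 80 °C. A six-membered palladacycle of divalent palladium forms at C6', and the C–O bond is made by reductive elimination from tetravalent palladium. This is a known lactonization of biaryl-2-carboxylic acids that avoids free radical cations. It makes no compound outside the list (F0).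

**Step 4.** The likely failure is metalation at C8, which lies between two oxygens, or addition of 7 to a second molecule of 6; either would lower conversion to 8. The fallback sets out from 3 and returns at 8, with the carboxyl built in before ring closure and the phenol masked so that no 4-hydroxycoumarin can form.
- Protection of 3 with MOMCl and i-Pr2NEt gives 1-[6-(methoxymethoxy)-2,3,4-trimethoxyphenyl]ethan-1-one F1.
- Claisen condensation with dibenzyl carbonate (NaH, THF) gives benzyl 3-[6-(methoxymethoxy)-2,3,4-trimethoxyphenyl]-3-oxopropanoate F2.
- C-aroylation of its magnesium enolate (MgCl2, Et3N, MeCN) with commercial 2,3,4-trimethoxybenzoyl chloride gives benzyl 3-[6-(methoxymethoxy)-2,3,4-trimethoxyphenyl]-3-oxo-2-(2,3,4-trimethoxybenzoyl)propanoate F3.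
- TFA in CH2Cl2 removes the acetal and cyclodehydrates to benzyl 5,6,7-trimethoxy-4-oxo-2-(2,3,4-trimethoxyphenyl)-4H-chromene-3-carboxylate F4.
- Hydrogenolysis (H2, Pd/C, palladium on carbon) gives 8 without base.

**Step 6.** The likely failure is relactonization on acidification outrunning decarboxylation, which returns 9. The other risk is retro-Claisen loss of an aroyl group from the triacylmethane stage in hot alkali. The fallback sets out from 9 and returns at 12. It caps the phenol so that the acid cannot reclose, and it removes the carboxyl without opening ring C.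
- Methanolysis of the lactone (K2CO3, MeOH) and benzylation of the freed phenoxide in the same flask (BnBr) give methyl 2-[6-(benzyloxy)-2,3,4-trimethoxyphenyl]-5,6,7-trimethoxy-4-oxo-4H-chromene-3-carboxylate F5.
- Cleavage at the ester methyl carbon (LiI, pyridine, reflux) gives 2-[6-(benzyloxy)-2,3,4-trimethoxyphenyl]-5,6,7-trimethoxy-4-oxo-4H-chromene-3-carboxylic acid F6.
- Silver-catalysed protodecarboxylation of this di-ortho-substituted acid (Ag2CO3 cat., AcOH, DMSO, 120 °C) gives 2-[6-(benzyloxy)-2,3,4-trimethoxyphenyl]-5,6,7-trimethoxy-4H-chromen-4-one F7.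
- Hydrogenolysis (H2, Pd/C) gives 12.

**Step 7.** The likely failure is further cleavage of the 6-methoxy group beside the newly formed boron chelate. The free 6'-phenol consumes reagent in an ill-defined way, and the excess then needed drives this second cleavage. The fallback sets out from 12 and returns at 14.
- Acetylation (Ac2O, pyridine) gives 3,4,5-trimethoxy-2-(5,6,7-trimethoxy-4-oxo-4H-chromen-2-yl)phenyl acetate F8.
- With a single boron-binding site, BCl3 (1.1 equiv, CH2Cl2, −78 → −20 °C) should then give 2-(5-hydroxy-6,7-dimethoxy-4-oxo-4H-chromen-2-yl)-3,4,5-trimethoxyphenyl acetate F9.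
- Brief methanolysis (K2CO3, MeOH, 0 °C) releases 14; if the acetate is lost during the Lewis acid step, the outcome is the same.

## Further compounds

F0 | step 5 | none | none
F1 | step 4 | 1-[6-(methoxymethoxy)-2,3,4-trimethoxyphenyl]ethan-1-one | CC(=O)c1c(OCOC)cc(OC)c(OC)c1OC
F2 | step 4 | benzyl 3-[6-(methoxymethoxy)-2,3,4-trimethoxyphenyl]-3-oxopropanoate | O=C(CC(=O)c1c(OCOC)cc(OC)c(OC)c1OC)OCc1ccccc1
F3 | step 4 | benzyl 3-[6-(methoxymethoxy)-2,3,4-trimethoxyphenyl]-3-oxo-2-(2,3,4-trimethoxybenzoyl)propanoate | O=C(OCc1ccccc1)C(C(=O)c1ccc(OC)c(OC)c1OC)C(=O)c1c(OCOC)cc(OC)c(OC)c1OC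
F4 | step 4 | benzyl 5,6,7-trimethoxy-4-oxo-2-(2,3,4-trimethoxyphenyl)-4H-chromene-3-carboxylate | O=C(OCc1ccccc1)c1c(-c2ccc(OC)c(OC)c2OC)oc2cc(OC)c(OC)c(OC)c2c1=O
F5 | step 6 | methyl 2-[6-(benzyloxy)-2,3,4-trimethoxyphenyl]-5,6,7-trimethoxy-4-oxo-4H-chromene-3-carboxylate | COC(=O)c1c(-c2c(OCc3ccccc3)cc(OC)c(OC)c2OC)oc2cc(OC)c(OC)c(OC)c2c1=O
F6 | step 6 | 2-[6-(benzyloxy)-2,3,4-trimethoxyphenyl]-5,6,7-trimethoxy-4-oxo-4H-chromene-3-carboxylic acid | OC(=O)c1c(-c2c(OCc3ccccc3)cc(OC)c(OC)c2OC)oc2cc(OC)c(OC)c(OC)c2c1=O
F7 | step 6 | 2-[6-(benzyloxy)-2,3,4-trimethoxyphenyl]-5,6,7-trimethoxy-4H-chromen-4-one | COc1cc(OCc2ccccc2)c(-c2cc(=O)c3c(OC)c(OC)c(OC)cc3o2)c(OC)c1OC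
F8 | step 7 | 3,4,5-trimethoxy-2-(5,6,7-trimethoxy-4-oxo-4H-chromen-2-yl)phenyl acetate | CC(=O)Oc1cc(OC)c(OC)c(OC)c1-c1cc(=O)c2c(OC)c(OC)c(OC)cc2o1
F9 | step 7 | 2-(5-hydroxy-6,7-dimethoxy-4-oxo-4H-chromen-2-yl)-3,4,5-trimethoxyphenyl acetate | CC(=O)Oc1cc(OC)c(OC)c(OC)c1-c1cc(=O)c2c(O)c(OC)c(OC)cc2o1
A1 | alternative 1 | 2-(benzyloxy)-4,5,6-trimethoxybenzonitrile oxide | COc1cc(OCc2ccccc2)c(C#[N+][O-])c(OC)c1OC
A2 | alternative 1 | 1-(benzyloxy)-2-ethynyl-3,4,5-trimethoxybenzene | COc1cc(OCc2ccccc2)c(C#C)c(OC)c1OC
A3 | alternative 1 | 3,5-bis[2-(benzyloxy)-4,5,6-trimethoxyphenyl]isoxazole | COc1cc(OCc2ccccc2)c(-c2cc(-c3c(OCc4ccccc4)cc(OC)c(OC)c3OC)on2)c(OC)c1OC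
A4 | alternative 2 | malonyl dichloride | O=C(Cl)CC(=O)Cl
A5 | alternative 2 | 1-(benzyloxy)-3,4,5-trimethoxybenzene | COc1cc(OCc2ccccc2)cc(OC)c1OC
A6 | alternative 2 | 1,3-bis[2-(benzyloxy)-4,5,6-trimethoxyphenyl]propane-1,3-dione | COc1cc(OCc2ccccc2)c(C(=O)CC(=O)c2c(OCc3ccccc3)cc(OC)c(OC)c2OC)c(OC)c1OC
A7 | alternative 3 | racemic 4-{6-[2-(benzyloxy)-4,5,6-trimethoxyphenyl]-4-oxo-4H-pyran-2-yl}-2,3-dimethoxycyclobut-2-en-1-one | COC1=C(OC)C(c2cc(=O)cc(-c3c(OCc4ccccc4)cc(OC)c(OC)c3OC)o2)C1=O
A8 | alternative 3 | 2-[6-(benzyloxy)-2,3,4-trimethoxyphenyl]-5-hydroxy-6,7-dimethoxy-4H-chromen-4-one | COc1cc(OCc2ccccc2)c(-c2cc(=O)c3c(O)c(OC)c(OC)cc3o2)c(OC)c1OC
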